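Retrosynthesis: the 7-O-methoxymethyl group and a removable bromine on C5 are put back. O1-C8a and C4-C4a of ring C are then cut together, leaving ring A as an aryne and rings B and D as an (S)-3-aryl-3-silyloxypropanoate.
Enabling feature: O1 and C4 sit on C8a and C4a, two neighbouring carbons of ring A. A triple bond across C8a-C4a can therefore accept the C2 oxygen and hand the resulting aryl anion to the C4 ester carbon.
Forward order: ring D is fused to ring B first (C-prenylation, propargyl ether and thermal rearrangement of 4-hydroxyacetophenone), and C4 is added by Claisen condensation. Ring A is made separately from hydroquinone as an ortho-silylaryl triflate, and ring C closes last.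
Stereochemistry: C2, the only stereocentre, is set by transfer hydrogenation of the beta-keto ester with RuCl(p-cymene)[(S,S)-TsDPEN]. Its C-O bond is never broken afterwards, and the later steps avoid free base.
End game: palladium-catalysed formate reduction of the C5 bromide, then acidic removal of the methoxymethyl group.

Key step: step 10

Remark: atoms O1 to C8a and rings A and C follow flavanone numbering; ring B is the benzene ring on C2 and ring D the dimethylpyran fused to it; the acetyl carbons of 4-hydroxyacetophenone become C2 and C3.

Step 1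
Reactants: 1 4-hydroxyacetophenone; 2 prenyl bromide (1-bromo-3-methylbut-2-ene)
Product: 3 C-prenyl phenol (1-[4-hydroxy-3-(3-methylbut-2-enyl)phenyl]ethanone)
Conditions: KOH (1.1 equiv), H2O, 0 °C to rt
Reagents that add atoms: none
Why: Phenoxide C-alkylation, in which water hydrogen-bonds the phenoxide oxygen so that the allylic bromide is taken up in part at the ortho carbon with the linear prenyl connectivity, a long-used if unselective entry to ortho-prenyl para-acylphenols whose neutral O-prenyl by-product is removed by base extraction.

Step 2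
Reactants: 3 C-prenyl phenol; 4 3-chloro-3-methylbut-1-yne
Product: 5 propargyl ether (1-[4-(2-methylbut-3-yn-2-yloxy)-3-(3-methylbut-2-enyl)phenyl]ethanone)
Conditions: K2CO3, KI (cat), CuI (cat), acetone, reflux
Reagents that add atoms: none
Why: Copper-assisted Williamson-type etherification of a phenol with a tertiary propargylic chloride, the standard way to 1,1-dimethylpropargyl aryl ethers, which leaves ketone and prenyl group untouched.

Step 3
Reactants: 5 propargyl ether
Product: 8 acetylchromene (1-[2,2-dimethyl-8-(3-methylbut-2-enyl)-2H-chromen-6-yl]ethanone), via allenylphenol 6 (not isolated), via ortho-quinone methide 7 (not isolated)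
Conditions: N,N-diethylaniline, 185 °C
Reagents that add atoms: none
Why: Aromatic propargyl Claisen rearrangement to the only free ortho carbon, tautomerisation to 6, 1,5-hydrogen shift to 7 and oxa-6π electrocyclisation, the established thermal route to 2,2-dimethyl-2H-chromenes, which closes ring D.

Step 4
Reactants: 8 acetylchromene
Product: 9 beta-keto ester (methyl 3-[2,2-dimethyl-8-(3-methylbut-2-enyl)-2H-chromen-6-yl]-3-oxopropanoate)
Conditions: NaH (2.5 equiv), (MeO)2CO, THF, reflux; AcOH quench
Reagents that add atoms: dimethyl carbonate COC(=O)OC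
Why: Crossed Claisen condensation of a methyl ketone enolate with dimethyl carbonate, driven by deprotonation of the beta-keto ester as it forms, on a substrate with no other acidic or electrophilic site.

Step 5
Reactants: 9 beta-keto ester
Product: 10 hydroxy ester (methyl (3S)-3-[2,2-dimethyl-8-(3-methylbut-2-enyl)-2H-chromen-6-yl]-3-hydroxypropanoate)
Conditions: RuCl(p-cymene)[(S,S)-TsDPEN] (1 mol %), HCO2H/Et3N (5:2), 30 °C
Reagents that add atoms: none
Why: Noyori-type asymmetric transfer hydrogenation of an aroylacetate, in which the contact between the cymene ligand and the ketone aryl group fixes the face of hydride delivery so that the (S,S) catalyst should give the S carbinol (the future C2) as it does with aryl alkyl ketones, while the outer-sphere hydride transfer ignores both alkenes.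

Step 6
Reactants: 10 hydroxy ester
Product: 11 silyl ether (methyl (3S)-3-[2,2-dimethyl-8-(3-methylbut-2-enyl)-2H-chromen-6-yl]-3-(trimethylsilyloxy)propanoate)
Conditions: TMSCl, Et3N, CH2Cl2, 0 °C; filtration, no aqueous work-up
Reagents that add atoms: chlorotrimethylsilane C[Si](C)(C)Cl
Why: Routine O-silylation of a secondary alcohol, which removes the only O-H proton and stores the hydroxyl as a fluoride-releasable alkoxide without touching the stereocentre.

Step 7
Reactants: 12 hydroquinone
Product: 13 mono-ether (4-(methoxymethoxy)phenol)
Conditions: 12 (3 equiv), MOMCl (1 equiv), K2CO3, acetone, 0 °C to rt, argon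
Reagents that add atoms: chloromethyl methyl ether COCCl
Why: Williamson-type O-alkylation under statistical control, in which the excess of diol limits double protection and water washing (diol) plus base extraction (mono-ether) should separate the components.

Step 8
Reactants: 13 mono-ether
Product: 14 dibromophenol (2,6-dibromo-4-(methoxymethoxy)phenol)
Conditions: NBS (2.05 equiv), i-Pr2NH (10 mol %), CH2Cl2, 0 °C to rt
Reagents that add atoms: N-bromosuccinimide O=C1CCC(=O)N1Br
Why: Electrophilic aromatic bromination steered by the free hydroxyl, the stronger donor, to its two ortho positions (para is blocked), under the amine-catalysed NBS protocol known for ortho-dibromination of phenols, which frees no HBr that could cleave the acetal.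

Step 9
Reactants: 14 dibromophenol
Product: 18 silylaryl triflate (2-bromo-4-(methoxymethoxy)-6-(trimethylsilyl)phenyl trifluoromethanesulfonate), via silyl ether 15 (not isolated), via aryllithium 16 (not isolated), via lithium phenoxide 17 (not isolated)
Conditions: HMDS, THF, 65 °C, then evaporation; n-BuLi (1.05 equiv), THF, -78 °C; Tf2O (1.2 equiv), -78 °C to 0 °C
Reagents that add atoms: hexamethyldisilazane C[Si](C)(C)N[Si](C)(C)C; trifluoromethanesulfonic anhydride O=S(=O)(OS(=O)(=O)C(F)(F)F)C(F)(F)F
Why: O-silylation, bromine-lithium exchange, retro-Brook rearrangement (1,3 shift of silicon from oxygen to carbon) and triflation of phenoxide 17, the standard telescoped route from 2-bromophenols to ortho-silylaryl triflates, in which the second bromine is meta to the lithiated carbon and so cannot be eliminated.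

Step 10
Reactants: 11 silyl ether; 18 silylaryl triflate
Product: 22 bromoflavanone ((2S)-5-bromo-2-[2,2-dimethyl-8-(3-methylbut-2-enyl)-2H-chromen-6-yl]-7-(methoxymethoxy)-2,3-dihydrochromen-4-one), via potassium alkoxide 19 (not isolated), via aryne 20 (not isolated), via aryl anion 21 (not isolated)
Conditions: 11 (1.0 equiv), 18 (1.5 equiv), KF (1.6 equiv), 18-crown-6 (1.6 equiv), THF, -20 °C to 0 °C, argon; pH 7 phosphate buffer at -20 °C
Reagents that add atoms: none
Why: Proposed new method: fluoride takes the O-silyl group from 11 and the C-silyl group from 18 (triflate then leaves), so alkoxide 19 and aryne 20 meet in a flask that holds no O-H acid; 19 adds to the aryne carbon meta to bromine (O1-C8a) and the aryl anion 21, now on C4a, attacks the ester carbonyl and expels methoxide (C4-C4a). Ring C closes in that second event by a 6-exo-trig acyl substitution. The closest known reaction type is the fluoride-induced annulation of arynes with methyl salicylates to xanthones, in which oxygen adds and the aryl anion then captures the ester; O-arylation of aliphatic alcohols by arynes under KF/18-crown-6 at low temperature is known too, whereas an aldol-type secondary alkoxide on a flexible tether is untested. No stereocentre is created: the C2-O bond stays intact throughout, so the S configuration set in step 5 passes unchanged into 22. The step needs oxygen on C8a and acyl on C4a, and the C5 bromine secures this, because its inductive pull bends the aryne so that the remote carbon is the more linear and electrophilic one and the negative charge develops next to the halogen, which should outweigh the weak opposite bias of the C7 oxygen. It also needs acyl capture to beat protonation, bromide loss, retro-aldol cleavage and base-induced opening of ring C, hence the silyl ether in place of the free alcohol, the sub-zero temperature, the cold buffered quench and the limited fluoride charge, which lets the expelled methoxide be used up on the remaining silicon centres as Me3SiOMe.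

Step 11
Reactants: 22 bromoflavanone
Product: 23 protected flavanone ((2S)-2-[2,2-dimethyl-8-(3-methylbut-2-enyl)-2H-chromen-6-yl]-7-(methoxymethoxy)-2,3-dihydrochromen-4-one)
Conditions: Pd(OAc)2 (5 mol %), PPh3 (20 mol %), HCO2H (3 equiv), Et3N (2.5 equiv), DMF, 60 °C
Reagents that add atoms: none
Why: Palladium-catalysed hydrodehalogenation with formate as hydride donor, in which zerovalent palladium inserts into the C5-Br bond activated by the ortho carbonyl, formate replaces bromide and loses CO2 and reductive elimination gives C5-H, while the excess of formic acid keeps the medium weakly acidic so that ring C should not open and the hindered alkenes of rings B and D should stay.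

Step 12
Reactants: 23 protected flavanone
Product: 24 target flavanone ((2S)-7-hydroxy-2-[2,2-dimethyl-8-(3-methylbut-2-enyl)-2H-chromen-6-yl]-2,3-dihydrochromen-4-one)
Conditions: HCl (3 M aq, 3 equiv), MeOH, 45 °C
Reagents that add atoms: none
Why: Acid-catalysed acetal exchange (methanolysis of an aryl methoxymethyl ether), routinely survived by prenyl and dimethylchromene groups that lack a free ortho hydroxyl, and safe for C2 because no base is present and the para oxygen of ring B is alkylated, which closes the quinone methide path to racemisation.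

Compound list
1 | 4-hydroxyacetophenone | CC(=O)c1ccc(O)cc1 | starting material
2 | prenyl bromide (1-bromo-3-methylbut-2-ene) | CC(C)=CCBr | starting material
3 | 1-[4-hydroxy-3-(3-methylbut-2-enyl)phenyl]ethanone | CC(=O)c1ccc(O)c(CC=C(C)C)c1 | intermediate
4 | 3-chloro-3-methylbut-1-yne | CC(C)(Cl)C#C | starting material
5 | 1-[4-(2-methylbut-3-yn-2-yloxy)-3-(3-methylbut-2-enyl)phenyl]ethanone | CC(=O)c1ccc(OC(C)(C)C#C)c(CC=C(C)C)c1 | intermediate
6 | allenylphenol, 1-[4-hydroxy-3-(3-methylbuta-1,2-dienyl)-5-(3-methylbut-2-enyl)phenyl]ethanone | CC(=O)c1cc(CC=C(C)C)c(O)c(C=C=C(C)C)c1 | intermediate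
7 | ortho-quinone methide, 4-acetyl-6-(3-methylbut-2-enylidene)-2-(3-methylbut-2-enyl)cyclohexa-2,4-dien-1-one | CC(=O)C1=CC(=CC=C(C)C)C(=O)C(CC=C(C)C)=C1 | intermediate
8 | 1-[2,2-dimethyl-8-(3-methylbut-2-enyl)-2H-chromen-6-yl]ethanone | CC(C)=CCc1cc(C(C)=O)cc2c1OC(C)(C)C=C2 | intermediate
9 | methyl 3-[2,2-dimethyl-8-(3-methylbut-2-enyl)-2H-chromen-6-yl]-3-oxopropanoate | CC(C)=CCc1cc(C(=O)CC(=O)OC)cc2c1OC(C)(C)C=C2 | intermediate
10 | methyl (3S)-3-[2,2-dimethyl-8-(3-methylbut-2-enyl)-2H-chromen-6-yl]-3-hydroxypropanoate | CC(C)=CCc1cc([C@@H](O)CC(=O)OC)cc2c1OC(C)(C)C=C2 | intermediate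
11 | methyl (3S)-3-[2,2-dimethyl-8-(3-methylbut-2-enyl)-2H-chromen-6-yl]-3-(trimethylsilyloxy)propanoate | CC(C)=CCc1cc([C@@H](O[Si](C)(C)C)CC(=O)OC)cc2c1OC(C)(C)C=C2 | intermediate
12 | hydroquinone | Oc1ccc(O)cc1 | starting material
13 | 4-(methoxymethoxy)phenol | COCOc1ccc(O)cc1 | intermediate
14 | 2,6-dibromo-4-(methoxymethoxy)phenol | COCOc1cc(Br)c(O)c(Br)c1 | intermediate
15 | [2,6-dibromo-4-(methoxymethoxy)phenoxy]trimethylsilane | COCOc1cc(Br)c(O[Si](C)(C)C)c(Br)c1 | intermediate
16 | [3-bromo-5-(methoxymethoxy)-2-(trimethylsilyloxy)phenyl]lithium | COCOc1cc(Br)c(O[Si](C)(C)C)c([Li])c1 | intermediate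
17 | lithium 2-bromo-4-(methoxymethoxy)-6-(trimethylsilyl)phenoxide | COCOc1cc(Br)c([O-])c([Si](C)(C)C)c1.[Li+] | intermediate
18 | 2-bromo-4-(methoxymethoxy)-6-(trimethylsilyl)phenyl trifluoromethanesulfonate | COCOc1cc(Br)c(OS(=O)(=O)C(F)(F)F)c([Si](C)(C)C)c1 | intermediate
19 | potassium (1S)-1-[2,2-dimethyl-8-(3-methylbut-2-enyl)-2H-chromen-6-yl]-3-methoxy-3-oxopropan-1-olate | CC(C)=CCc1cc([C@@H]([O-])CC(=O)OC)cc2c1OC(C)(C)C=C2.[K+] | intermediate
20 | 3-bromo-5-(methoxymethoxy)benzyne | COCOC1=CC#CC(Br)=C1 | intermediate
21 | aryl anion (potassium salt), methyl (3S)-3-[3-bromo-5-(methoxymethoxy)-2-potassiophenoxy]-3-[2,2-dimethyl-8-(3-methylbut-2-enyl)-2H-chromen-6-yl]propanoate | CC(C)=CCc1cc([C@@H](Oc2cc(OCOC)cc(Br)[c-]2)CC(=O)OC)cc2c1OC(C)(C)C=C2.[K+] | intermediate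
22 | (2S)-5-bromo-2-[2,2-dimethyl-8-(3-methylbut-2-enyl)-2H-chromen-6-yl]-7-(methoxymethoxy)-2,3-dihydrochromen-4-one | CC(C)=CCc1cc([C@@H]2CC(=O)c3c(Br)cc(OCOC)cc3O2)cc2c1OC(C)(C)C=C2 | intermediate
23 | (2S)-2-[2,2-dimethyl-8-(3-methylbut-2-enyl)-2H-chromen-6-yl]-7-(methoxymethoxy)-2,3-dihydrochromen-4-one | CC(C)=CCc1cc([C@@H]2CC(=O)c3ccc(OCOC)cc3O2)cc2c1OC(C)(C)C=C2 | intermediate
24 | (2S)-7-hydroxy-2-[2,2-dimethyl-8-(3-methylbut-2-enyl)-2H-chromen-6-yl]-2,3-dihydrochromen-4-one | CC(C)=CCc1cc([C@@H]2CC(=O)c3ccc(O)cc3O2)cc2c1OC(C)(C)C=C2 | target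

Total step count: 12. Longest linear sequence: 9 (steps 1 to 6 and 10 to 12, from 1).

Steps most likely to fail

**Step 10.** Several processes compete with the annulation:
- The aryl anion may pick up a proton from a C-H acid before it reaches the ester.
- It may expel the neighbouring bromide and form a second aryne.
- The unveiled alkoxide may fragment by retro-aldol cleavage or eliminate.
- The flavanone may be enolised, so that ring C opens and the C2 configuration is lost.
- The alkoxide may add in part to the wrong aryne carbon.
- The alkenes of rings B and D may consume aryne by ene reaction or cycloaddition.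

The fallback closes ring C by known chemistry in two separate events: C4-C4a by aryllithium addition to a Weinreb amide, and O1-C2 by an intramolecular Mitsunobu reaction with inversion. It sets out from 9, which RuCl(p-cymene)[(R,R)-TsDPEN] and HCO2H/Et3N reduce to methyl (3R)-3-[2,2-dimethyl-8-(3-methylbut-2-enyl)-2H-chromen-6-yl]-3-hydroxypropanoate F1. MeNH(OMe)·HCl and i-PrMgCl in THF at -20 °C convert this into (3R)-3-[2,2-dimethyl-8-(3-methylbut-2-enyl)-2H-chromen-6-yl]-3-hydroxy-N-methoxy-N-methylpropanamide F2.

Commercial 4-bromoresorcinol is alkylated with MOMCl and i-Pr2NEt at the hydroxyl remote from bromine to give 2-bromo-5-(methoxymethoxy)phenol F3. n-BuLi (2 equiv, THF, -78 °C) turns F3 into lithium 2-lithio-5-(methoxymethoxy)phenoxide F4. Addition of F4 to the magnesium alkoxide of F2 gives (3R)-3-[2,2-dimethyl-8-(3-methylbut-2-enyl)-2H-chromen-6-yl]-3-hydroxy-1-[2-hydroxy-4-(methoxymethoxy)phenyl]propan-1-one F5. PPh3 and DIAD in THF at 0 °C then close ring C with inversion to the S configuration. The route is rejoined at 23, so step 11 is no longer needed.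

**Step 11.** Warm amine formate may erode the C2 configuration through reversible opening of ring C, and palladium hydride may shift or saturate the alkenes of rings B and D. The fallback replaces the two-electron palladium cycle by a neutral radical chain. From 22, Bu3SnH and AIBN in toluene at 80 °C abstract the bromine and deliver hydrogen to the aryl radical, and the route is rejoined at 23 without any new compound.

**Step 1.** The prenylation may suffer from poor carbon versus oxygen selectivity and from double alkylation. The fallback brings the prenyl group in last by cross-coupling. From 1, NIS and catalytic TsOH in MeCN give 1-(4-hydroxy-3-iodophenyl)ethanone F6. Etherification with 4 under the conditions of step 2 gives 1-[3-iodo-4-(2-methylbut-3-yn-2-yloxy)phenyl]ethanone F7. Heating as in step 3 gives 1-(8-iodo-2,2-dimethyl-2H-chromen-6-yl)ethanone F8. Stille coupling with tributyl(3-methylbut-2-enyl)stannane (Pd(PPh3)4, DMF, 80 °C) rejoins the route at 8.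

Further compounds
F1 | step 10 | methyl (3R)-3-[2,2-dimethyl-8-(3-methylbut-2-enyl)-2H-chromen-6-yl]-3-hydroxypropanoate | CC(C)=CCc1cc([C@H](O)CC(=O)OC)cc2c1OC(C)(C)C=C2
F2 | step 10 | (3R)-3-[2,2-dimethyl-8-(3-methylbut-2-enyl)-2H-chromen-6-yl]-3-hydroxy-N-methoxy-N-methylpropanamide | CC(C)=CCc1cc([C@H](O)CC(=O)N(C)OC)cc2c1OC(C)(C)C=C2
F3 | step 10 | 2-bromo-5-(methoxymethoxy)phenol | COCOc1ccc(Br)c(O)c1
F4 | step 10 | lithium 2-lithio-5-(methoxymethoxy)phenoxide | COCOc1ccc([Li])c([O-])c1.[Li+]
F5 | step 10 | (3R)-3-[2,2-dimethyl-8-(3-methylbut-2-enyl)-2H-chromen-6-yl]-3-hydroxy-1-[2-hydroxy-4-(methoxymethoxy)phenyl]propan-1-one | CC(C)=CCc1cc([C@H](O)CC(=O)c3ccc(OCOC)cc3O)cc2c1OC(C)(C)C=C2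
F0 | step 11 | none | none
F6 | step 1 | 1-(4-hydroxy-3-iodophenyl)ethanone | CC(=O)c1ccc(O)c(I)c1
F7 | step 1 | 1-[3-iodo-4-(2-methylbut-3-yn-2-yloxy)phenyl]ethanone | CC(=O)c1ccc(OC(C)(C)C#C)c(I)c1
F8 | step 1 | 1-(8-iodo-2,2-dimethyl-2H-chromen-6-yl)ethanone | CC(=O)c1cc(I)c2OC(C)(C)C=Cc2c1
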